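**Retrosynthetic overview**
- The target, 3'-hydroxy-5,6,7,2'-tetramethoxyisoflavone, is reached by debenzylation of its 3'-O-benzyl ether 17; nothing else needs unmasking.
- Ring C of 17 is opened at O1–C8a, C4–C4a and O1–C2, giving 3,4,5-trimethoxybenzyne (from silyl triflate 5) and the β-methoxyacrylic acid 14, which carries C2, C3, C4 and ring B.
- The strategy rests on one structural feature: ring C is fused to ring A across C4a–C8a, and the C5 methoxy group of the 5,6,7-trimethoxy ring A is the direct neighbour of C4a. An aryne spanning C4a/C8a is therefore a 3-alkoxybenzyne, biased to accept oxygen at C8a and the acyl carbon at C4a.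
- 5 comes from 3,4,5-trimethoxyphenol (bromination, O-silylation, retro-Brook/triflation). 14 comes from 2,3-dihydroxybenzaldehyde (selective benzylation, methylation, one-carbon homologation, formylation/O-methylation, saponification).
- Rings A and B are bought intact; ring C is the only ring formed, in step 11.

Key step: step 11

Remark: 12 is drawn as its enol tautomer, 9 is taken as an alkene-isomer mixture racemic at sulfur, and the E geometry of 13, 14 and 16 is the expected major isomer; none of these elements survives into the achiral target.

**Route**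

Step 1
Reactants: 1 3,4,5-trimethoxyphenol
Product: 2 2-bromo-3,4,5-trimethoxyphenol
Conditions: NBS (1.0 equiv), CH2Cl2, −78 °C to 0 °C
Reagents that add atoms: N-bromosuccinimide, O=C1CCC(=O)N1Br
Why: Electrophilic aromatic bromination at one of the two equivalent positions ortho to the hydroxyl group (also para to a methoxy group), with one equivalent of NBS at low temperature to hold the reaction at the monobromide and avoid quinone formation.

Step 2
Reactants: 2 2-bromo-3,4,5-trimethoxyphenol
Product: 3 (2-bromo-3,4,5-trimethoxyphenoxy)trimethylsilane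
Conditions: HMDS, THF, 70 °C; volatiles removed in vacuo, crude used directly
Reagents that add atoms: hexamethyldisilazane, C[Si](C)(C)N[Si](C)(C)C
Why: O-silylation of a phenol by HMDS, whose only by-product is volatile ammonia, so the moisture-sensitive aryl silyl ether can be carried on without purification.

Step 3
Reactants: 3 (2-bromo-3,4,5-trimethoxyphenoxy)trimethylsilane
Product: 5 3,4,5-trimethoxy-2-(trimethylsilyl)phenyl trifluoromethanesulfonate, via lithium 3,4,5-trimethoxy-2-(trimethylsilyl)phenoxide 4 (not isolated)
Conditions: n-BuLi, THF, −100 °C to −78 °C; then Tf2O, −100 °C to rt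
Reagents that add atoms: trifluoromethanesulfonic anhydride, O=S(=O)(OS(=O)(=O)C(F)(F)F)C(F)(F)F
Why: Bromine–lithium exchange is followed by a retro-Brook 1,3 O-to-C silyl shift to the lithium phenoxide, which is triflated in the same flask, the standard entry to ortho-silylaryl triflate aryne precursors.

Step 4
Reactants: 6 2,3-dihydroxybenzaldehyde
Product: 7 3-(benzyloxy)-2-hydroxybenzaldehyde
Conditions: NaH (2.2 equiv), DMSO, rt; then BnBr (1.0 equiv), rt; aq. HCl work-up
Reagents that add atoms: benzyl bromide, BrCc1ccccc1
Why: Williamson etherification of the dianion, in which the 2-phenoxide is conjugated with and chelated to the formyl group so that one equivalent of benzyl bromide should react at the more nucleophilic 3-oxygen.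

Step 5
Reactants: 7 3-(benzyloxy)-2-hydroxybenzaldehyde
Product: 8 3-(benzyloxy)-2-methoxybenzaldehyde
Conditions: MeI, K2CO3, DMF, rt
Reagents that add atoms: iodomethane, CI
Why: Williamson methylation of the remaining chelated phenol, for which carbonate in a dipolar aprotic solvent is sufficient.

Step 6
Reactants: 8 3-(benzyloxy)-2-methoxybenzaldehyde
Product: 9 1-(benzyloxy)-2-methoxy-3-[2-(methylsulfinyl)-2-(methylthio)ethenyl]benzene
Conditions: methyl (methylthio)methyl sulfoxide, benzyltrimethylammonium hydroxide (cat.), THF, reflux
Reagents that add atoms: methyl (methylthio)methyl sulfoxide, CSCS(C)=O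
Why: Knoevenagel-type condensation of a non-enolisable aryl aldehyde with the stabilised carbanion of the formaldehyde dithioacetal S-oxide gives the ketene dithioacetal monoxide, a masked arylacetic acid.

Step 7
Reactants: 9 1-(benzyloxy)-2-methoxy-3-[2-(methylsulfinyl)-2-(methylthio)ethenyl]benzene
Product: 10 methyl 2-(3-(benzyloxy)-2-methoxyphenyl)acetate
Conditions: HCl (gas), MeOH, 0 °C to rt
Reagents that add atoms: methanol, CO
Why: Acid-promoted methanolysis of the ketene dithioacetal S-oxide (Pummerer-type, internal redox) unveils the methyl arylacetate, completing the one-carbon homologation under conditions a benzyl aryl ether tolerates.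

Step 8
Reactants: 10 methyl 2-(3-(benzyloxy)-2-methoxyphenyl)acetate; 11 methyl formate
Product: 12 methyl 2-(3-(benzyloxy)-2-methoxyphenyl)-3-hydroxyacrylate
Conditions: NaH, HCO2Me (excess), THF, 0 °C to rt; aq. HCl work-up
Reagents that add atoms: methyl formate (compound 11), COC=O
Why: Crossed Claisen condensation of the arylacetate enolate with a non-enolisable formate, driven forward by deprotonation of the acidic α-formyl ester product.

Step 9
Reactants: 12 methyl 2-(3-(benzyloxy)-2-methoxyphenyl)-3-hydroxyacrylate
Product: 13 methyl (E)-2-(3-(benzyloxy)-2-methoxyphenyl)-3-methoxyacrylate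
Conditions: Me2SO4, K2CO3, DMF, rt
Reagents that add atoms: dimethyl sulfate, COS(=O)(=O)OC
Why: O-alkylation of the formyl ester enolate by a hard methylating agent gives the β-methoxyacrylate, expected mainly as the E isomer with methoxy anti to the ester, as in the standard preparation of strobilurin-type toxophores.

Step 10
Reactants: 13 methyl (E)-2-(3-(benzyloxy)-2-methoxyphenyl)-3-methoxyacrylate
Product: 14 (E)-2-(3-(benzyloxy)-2-methoxyphenyl)-3-methoxyacrylic acid
Conditions: LiOH·H2O, THF/MeOH/H2O, 40 °C; then 1 M HCl to pH 3–4, 0 °C, immediate extraction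
Reagents that add atoms: lithium hydroxide, [Li+].[OH-]
Why: Saponification of the methyl ester by acyl substitution, with cold and only mildly acidic work-up so that the enol ether of the vinylogous carbonate is not hydrolysed.

Step 11
Reactants: 5 3,4,5-trimethoxy-2-(trimethylsilyl)phenyl trifluoromethanesulfonate; 14 (E)-2-(3-(benzyloxy)-2-methoxyphenyl)-3-methoxyacrylic acid
Product: 17 3-(3-(benzyloxy)-2-methoxyphenyl)-5,6,7-trimethoxy-4H-chromen-4-one, via 3,4,5-trimethoxybenzyne 15 (not isolated), via ortho-hydroxyaryl methoxyenone 16 (not isolated)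
Conditions: CsF (4 equiv), 5 (1.5 equiv), dry THF, sealed tube, 125 °C; cat. HCl, MeOH, 50 °C on the crude only if open-chain 16 remains
Reagents that add atoms: none
Why: Proposed new method: fluoride removes the silyl group of 5 and triflate departs to give aryne 15; the cesium carboxylate of 14 adds through oxygen, the ortho-aryl anion so formed attacks its own ester carbonyl (4-exo-trig), and the benzoxetene alkoxide opens to the ortho-acyl phenoxide of 16, an anionic Fries-type shift that creates the C8a–O1 and C4a–C4 bonds. The closest known reaction type is the fluoride-induced C–O insertion of arynes into carboxylic acids to give ortho-hydroxyaryl ketones, which with arylpropiolic acids runs on in the same pot to flavones; a β-methoxyacrylic acid as partner is the new element. Ring C then closes by 6-endo-trig oxa-Michael addition of the phenoxide oxygen to the β-methoxy enone carbon (C2) and E1cB loss of methoxide, the addition–elimination by which ortho-hydroxyaryl β-alkoxy and β-amino enones are routinely converted into chromones, so the alkene geometry of 14 is of no consequence. No stereocenter is formed. The one selectivity required is the orientation of addition to the unsymmetrical aryne: the methoxy group flanking the triple bond (the future C5 methoxy) makes the remote aryne carbon the electrophilic site and stabilises negative charge at the adjacent carbon, so oxygen should enter at C8a and the acyl group at C4a. Dry conditions and excess CsF hold the acid as its carboxylate and limit protonation of the aryl anion to the simple aryl ester.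

Step 12
Reactants: 17 3-(3-(benzyloxy)-2-methoxyphenyl)-5,6,7-trimethoxy-4H-chromen-4-one
Product: 18 3-(3-hydroxy-2-methoxyphenyl)-5,6,7-trimethoxy-4H-chromen-4-one (target)
Conditions: H2 (1 atm), 10% Pd/C, EtOAc/MeOH, rt, stopped when 17 is consumed
Reagents that add atoms: none
Why: Catalytic hydrogenolysis of the benzyl aryl ether is expected to be much faster at atmospheric pressure than reduction of the conjugated C2=C3 bond of the chromone, so stopping at consumption of 17 should deliver the free 3'-phenol.

**Compound list**
1 | 3,4,5-trimethoxyphenol | COc1cc(O)cc(OC)c1OC | starting material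
2 | 2-bromo-3,4,5-trimethoxyphenol | COc1cc(O)c(Br)c(OC)c1OC | intermediate
3 | (2-bromo-3,4,5-trimethoxyphenoxy)trimethylsilane | COc1cc(O[Si](C)(C)C)c(Br)c(OC)c1OC | intermediate
4 | lithium 3,4,5-trimethoxy-2-(trimethylsilyl)phenoxide (not isolated) | [Li+].[O-]c1cc(OC)c(OC)c(OC)c1[Si](C)(C)C | intermediate
5 | 3,4,5-trimethoxy-2-(trimethylsilyl)phenyl trifluoromethanesulfonate | COc1cc(OS(=O)(=O)C(F)(F)F)c([Si](C)(C)C)c(OC)c1OC | intermediate
6 | 2,3-dihydroxybenzaldehyde | O=Cc1cccc(O)c1O | starting material
7 | 3-(benzyloxy)-2-hydroxybenzaldehyde | O=Cc1cccc(OCc2ccccc2)c1O | intermediate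
8 | 3-(benzyloxy)-2-methoxybenzaldehyde | COc1c(C=O)cccc1OCc1ccccc1 | intermediate
9 | 1-(benzyloxy)-2-methoxy-3-[2-(methylsulfinyl)-2-(methylthio)ethenyl]benzene (alkene isomers, racemic at sulfur) | COc1c(C=C(SC)S(C)=O)cccc1OCc1ccccc1 | intermediate
10 | methyl 2-(3-(benzyloxy)-2-methoxyphenyl)acetate | COC(=O)Cc1cccc(OCc2ccccc2)c1OC | intermediate
11 | methyl formate | COC=O | starting material
12 | methyl 2-(3-(benzyloxy)-2-methoxyphenyl)-3-hydroxyacrylate (enol tautomer of the α-formyl ester) | COC(=O)C(=CO)c1cccc(OCc2ccccc2)c1OC | intermediate
13 | methyl (E)-2-(3-(benzyloxy)-2-methoxyphenyl)-3-methoxyacrylate | CO/C=C(/C(=O)OC)c1cccc(OCc2ccccc2)c1OC | intermediate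
14 | (E)-2-(3-(benzyloxy)-2-methoxyphenyl)-3-methoxyacrylic acid | CO/C=C(/C(=O)O)c1cccc(OCc2ccccc2)c1OC | intermediate
15 | 3,4,5-trimethoxybenzyne (not isolated) | COC1=C(OC)C(OC)=CC#C1 | intermediate
16 | (E)-2-(3-(benzyloxy)-2-methoxyphenyl)-1-(6-hydroxy-2,3,4-trimethoxyphenyl)-3-methoxyprop-2-en-1-one (not isolated; present as its cesium phenoxide) | CO/C=C(/C(=O)c1c(O)cc(OC)c(OC)c1OC)c1cccc(OCc2ccccc2)c1OC | intermediate
17 | 3-(3-(benzyloxy)-2-methoxyphenyl)-5,6,7-trimethoxy-4H-chromen-4-one | COc1cc2occ(-c3cccc(OCc4ccccc4)c3OC)c(=O)c2c(OC)c1OC | intermediate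
18 | 3-(3-hydroxy-2-methoxyphenyl)-5,6,7-trimethoxy-4H-chromen-4-one | COc1cc2occ(-c3cccc(O)c3OC)c(=O)c2c(OC)c1OC | target

**Totals**
Total step count: 12.
Longest linear sequence: 9 steps (6 to 18 through steps 4–12); the ring A branch (steps 1–3) joins at step 11.

**Steps most likely to fail, with fallbacks**

1. Step 11 (proposed new method). The aryl anion may be protonated before the acyl shift, so that only O-arylation to the aryl ester takes place. The carboxylate may also add with the opposite orientation, or the enol ether acid may break down under hot fluoride. The fallback uses known chemistry, sets out from 1 and 8, and returns at 17. Phenol 1 would be C-acetylated ortho to the hydroxyl group (Ac2O, BF3·OEt2, 80 °C) to give 1-(6-hydroxy-2,3,4-trimethoxyphenyl)ethan-1-one F1. Claisen–Schmidt condensation of this ketone with aldehyde 8 (KOH, EtOH, rt) should give the chalcone (E)-3-(3-(benzyloxy)-2-methoxyphenyl)-1-(6-hydroxy-2,3,4-trimethoxyphenyl)prop-2-en-1-one F2. Oxidative 1,2-aryl migration with Tl(NO3)3·3H2O (trivalent thallium nitrate) in MeOH/HC(OMe)3 would then move ring B to the α-carbon and give racemic 2-(3-(benzyloxy)-2-methoxyphenyl)-1-(6-hydroxy-2,3,4-trimethoxyphenyl)-3,3-dimethoxypropan-1-one F3; the chelated, acyl-deactivated phenol is expected to survive the oxidant. Brief heating with HCl in MeOH closes ring C with loss of methanol and delivers 17.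

2. Step 10. The enol ether may be lost during saponification or acidification, by conjugate addition of hydroxide or by acid hydrolysis to the α-formyl acid followed by decarboxylation. The fallback sets out from 13 and returns at 17 without ever making the free acid. Anhydrous ester cleavage with KOSiMe3 in dry THF should give potassium (E)-2-(3-(benzyloxy)-2-methoxyphenyl)-3-methoxyacrylate F4, which is dried and used directly as the carboxylate partner with 5 and CsF under the conditions of step 11.

3. Step 3. The O-to-C silyl shift in the crowded aryllithium may be incomplete, the aryllithium may be quenched to the debrominated phenol, or silicon may be lost during triflation. The fallback sets out from 1 and returns at 5, bypassing 2 and 3. Carbamoylation with isopropyl isocyanate (Et3N, CH2Cl2) would give 3,4,5-trimethoxyphenyl N-isopropylcarbamate F5. In-situ N-silylation (TMSOTf, TMEDA), carbamate-directed ortho-lithiation (n-BuLi, TMEDA, Et2O, −78 °C; both ortho positions are equivalent and each is also flanked by a methoxy group), TMSCl quench and mild acid work-up would give 3,4,5-trimethoxy-2-(trimethylsilyl)phenyl N-isopropylcarbamate F6. Cleavage of the carbamate with Et2NH and DBU in MeCN releases 3,4,5-trimethoxy-2-(trimethylsilyl)phenol F7, which is triflated in the same pot with PhNTf2 to give 5.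

**Further compounds**
F1 | step 11 | 1-(6-hydroxy-2,3,4-trimethoxyphenyl)ethan-1-one | CC(=O)c1c(O)cc(OC)c(OC)c1OC
F2 | step 11 | (E)-3-(3-(benzyloxy)-2-methoxyphenyl)-1-(6-hydroxy-2,3,4-trimethoxyphenyl)prop-2-en-1-one | COc1cc(O)c(C(=O)/C=C/c2cccc(OCc3ccccc3)c2OC)c(OC)c1OC
F3 | step 11 | racemic 2-(3-(benzyloxy)-2-methoxyphenyl)-1-(6-hydroxy-2,3,4-trimethoxyphenyl)-3,3-dimethoxypropan-1-one | COC(OC)C(C(=O)c1c(O)cc(OC)c(OC)c1OC)c1cccc(OCc2ccccc2)c1OC
F4 | step 10 | potassium (E)-2-(3-(benzyloxy)-2-methoxyphenyl)-3-methoxyacrylate | [K+].CO/C=C(/C(=O)[O-])c1cccc(OCc2ccccc2)c1OC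
F5 | step 3 | 3,4,5-trimethoxyphenyl N-isopropylcarbamate | COc1cc(OC(=O)NC(C)C)cc(OC)c1OC
F6 | step 3 | 3,4,5-trimethoxy-2-(trimethylsilyl)phenyl N-isopropylcarbamate | COc1cc(OC(=O)NC(C)C)c([Si](C)(C)C)c(OC)c1OC
F7 | step 3 | 3,4,5-trimethoxy-2-(trimethylsilyl)phenol | COc1cc(O)c([Si](C)(C)C)c(OC)c1OC
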